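**Numbering used throughout.** Ring A is the ten-membered carbocycle C1–C10 and ring B the lactone (O6, C12, C11, C7, C6). In the order of the target SMILES: acrylate–O8–C8–C9–C10(C14H3)=C1–C2–C3–C4(C15H2OH)=C5–C6–O6–C12(=O)–C11(C13H3)–C7. Compound numbers 1–34 are fixed in the steps and the list below.

## Analysis of the target

The target is a germacranolide: a cyclodeca-1(10),4-diene (ring A) with two trisubstituted ring olefins (C9 trans to C2, C3 trans to C6), fused at C6–C7 to an α-methyl-γ-butyrolactone (ring B), with a 2-(hydroxymethyl)acrylate on O8 and a free primary allylic alcohol at C15. The four stereocentres are contiguous (C11 R, C7 S, C6 R, C8 S): H6 and H7 are cis, O8 is cis to the C7–C11 bond, so the C7 branch is cis to both flanking oxygens on ring A, and the C13 methyl is trans to C8 on the convex face of ring B. The 1,5-diene undergoes Cope rearrangement to an elemane on heating and transannular cyclisation in acid, C6–O is an allylic acyloxy group, the acrylate is a Michael acceptor, and a free O8 or O15 invites acyl migration. The synthesis is hard because a ten-membered ring with two E-trisubstituted olefins must be closed, and because C7 must end up cis to both oxygens, whereas chair-like closures of this ring put the C8 oxygen trans to the C7 branch. The feature the route is built on is that C6 is an allylic, oxygen-bearing carbon (next to C5=C4) bonded to C7, while O6 is tied through C12 to C11 on C7: the atoms C6, O6, C12, C11 and C7 are the five atoms of a [2,3]-sigmatropic array, and ring A plus the bridge O6–C12–C11 is a thirteen-membered cyclic diallyl ether. A second feature is that the C15 oxygen sits on C4 cis to C6, so its lithium alkoxide can hold a base next to C6–H and cannot act as a leaving group.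

## Retrosynthetic reasoning

**34 ⇒ 33.** Only the two silyl ethers (O15 and the side-chain oxygen) are removed last, under buffered fluoride, so that the acrylate, the lactone and the diene never meet strong acid or base.

**33 ⇒ 29 + 32.** The O8–acyl bond is cut, and it is cut with inversion at C8 (Mitsunobu). The ring contraction below delivers the C8 oxygen trans to the C7 branch (8R), so the same step that installs the ester from acid 32 must turn C8 into the 8S configuration of the target.

**29 ⇒ 28 ⇒ 27 ⇒ 26 ⇒ 24.** The lactone carbonyl C12 is traced back to the terminal methylene of an isopropenyl group on C7. Forward, this is hydroboration (26), oxidative lactonisation onto O6 (27) and base equilibration of C11 (28), where the methyl settles trans to C8 on the convex face. Nothing new is needed at C6 or C7.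

**24 ⇒ 22 (key disconnection).** The C6–C7 bond is cut and O6 is reconnected to C12, which turns ring A into the thirteen-membered cyclic diallyl ether 22. Forward, one [2,3]-Wittig rearrangement contracts the ring from 13 to 10, forms C6–C7 and sets C6 and C7 together, relayed from C8. It is cut here because every other ring bond of ring A would require a direct ten-membered closure.

**22 ⇒ 20.** The ether bond O6–C12 is cut to the open-chain bis-allylic diol 20. Whichever hydroxyl is activated, the same ether results, so the two ends need not be differentiated.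

**20 ⇒ 19 ⇒ 18.** The Z olefin C7=C11 is cut to the α-alkoxy aldehyde 18. A Z-selective phosphonate olefination brings in C11, C12 and C13, and one hydride reduction then frees both allylic alcohols of 20.

**18 ⇒ 17 ⇒ 16 ⇒ 14 + 8.** The C8–C9 bond is cut between the allylic iodide 8 and the chiral glycolate imide 14. This is the only stereocentre bought with a chiral auxiliary; C6, C7 and C11 are relayed from it.

**8 ⇒ 7 ⇒ 6 ⇒ 3 + 4.** The C3–C4 bond is cut. Syn-carbocupration of alkynoate 3 by the Grignard reagent from bromide 4 sets the C4=C5 geometry, and an allylic oxidation of the terminal isopropylidene group of 6 sets the C1=C10 geometry and functionalises C9.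

**Small pieces.** 3 comes from 1; 14 from 9 and 12 via 10 and 11; 32 from 30 via 31.

## Alternatives that were turned down

**Alternative 1: (the textbook route) intramolecular carbonyl allylation closing C6–C7.**
- Disconnection: C6–C7, back to an open-chain enal carrying a 2-(bromomethyl)enoate, A1.
- Forward key step: CrCl2-mediated Nozaki–Hiyama–Kishi-type allylation with spontaneous lactonisation to the α-methylene lactone A2.
- Why turned down: the allylchromium equilibrates and adds through a metal-bound chair, which favours the 6,7-trans adduct for either bromide geometry, whereas the target is 6,7-cis. A direct ten-membered closure also needs high dilution on a Z/E-labile enal. The exocyclic methylene of A2 must then be reduced, and kinetic protonation would put the C13 methyl on the concave face. It is also the disconnection most chemists would draw first.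

**Alternative 2: anionic oxy-Cope ring expansion.**
- Disconnection: C8–C9, with C6 as a ketone, back to a 1,2-dialkenylcyclohexenol A3 (a six-membered ring C1–C6).
- Forward key step: [3,3]-shift of the potassium alkoxide of A3 to the cyclodecadienone A4.
- Why turned down: C4=C5 lies inside the six-membered ring of A3 and therefore emerges with C3 cis to C6 in A4, the wrong geometry, which costs an isomerisation on a sensitive dienone. C7 is formed as an enolate carbon, so its configuration is left to protonation. The C6 ketone needs a separate stereoselective reduction, and the 2-metallated 1-alkoxydiene needed to make A3 is not a simple reagent.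

**Alternative 3: boronate (Grob-type) fragmentation of a decalin.**
- Disconnection: reconnect C5–C10 to a eudesmane-type 4-ene mesylate A5.
- Forward key step: hydroboration at C4 and base-induced fragmentation (B–C4, C5–C10 and C1–OMs) to both ring olefins at once.
- Why turned down: a boron on C4 has the C15 oxygen in the β-position and the C6 oxygen next door, so β-elimination competes with fragmentation. The tetrasubstituted olefin must be hydroborated with defined regio- and facial selectivity. A5 needs six stereocentres, one of them a quaternary C10 that is destroyed, which costs more steps than the ring is worth.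

Key step: step 14

Assumption: the oxan-2-yl (THP) acetal carbon is carried as both epimers (compounds 10, 11, 13–28) and C11 as both epimers in 25–27; steps 17 and 18 merge these mixtures.

## Route

Step 1
Reactants: 1 tri(propan-2-yl)(prop-2-yn-1-yloxy)silane
Product: 3 ethyl 4-{[tri(propan-2-yl)silyl]oxy}but-2-ynoate, via lithium acetylide 2 (not isolated)
Conditions: n-BuLi, THF, −78 °C; ClCO2Et, −78 → 0 °C
Reagents that add atoms: ethyl chloroformate, CCOC(=O)Cl
Why: Deprotonation of the terminal alkyne and C-acylation of the acetylide by the chloroformate (alkynoate synthesis); no stereocentre is involved.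

Step 2
Reactants: 4 5-bromo-2-methylpent-2-ene; 3 ethyl 4-{[tri(propan-2-yl)silyl]oxy}but-2-ynoate
Product: 6 ethyl (2Z)-7-methyl-3-({[tri(propan-2-yl)silyl]oxy}methyl)octa-2,6-dienoate, via Grignard reagent 5 (not isolated)
Conditions: Mg, THF; CuBr·SMe2, −40 °C; 3, −78 °C; NH4Cl (aq), −78 °C
Reagents that add atoms: none
Why: Syn-carbocupration (conjugate addition of an alkylcopper reagent to an alkynoate): the alkyl group and the proton end up cis, so C3 is trans to the ester carbon C6 and C15H2O is cis to it, the C4=C5 geometry of the target; quenching at −78 °C prevents isomerisation of the alkenylcopper.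

Step 3
Reactants: 6 ethyl (2Z)-7-methyl-3-({[tri(propan-2-yl)silyl]oxy}methyl)octa-2,6-dienoate
Product: 7 ethyl (2Z,6E)-8-hydroxy-7-methyl-3-({[tri(propan-2-yl)silyl]oxy}methyl)octa-2,6-dienoate
Conditions: SeO2 (0.3 equiv), t-BuOOH, salicylic acid (cat.), CH2Cl2, 0 °C → rt
Reagents that add atoms: selenium dioxide (catalytic oxygen carrier), O=[Se]=O; tert-butyl hydroperoxide (terminal oxidant), CC(C)(C)OO
Why: Riley allylic oxidation (ene reaction, then [2,3]-shift), which on a terminal isopropylidene group oxidises the methyl trans to the chain and so fixes C1=C10 with C9 trans to C2; the enoate olefin is too electron-poor to react.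

Step 4
Reactants: 7 ethyl (2Z,6E)-8-hydroxy-7-methyl-3-({[tri(propan-2-yl)silyl]oxy}methyl)octa-2,6-dienoate
Product: 8 ethyl (2Z,6E)-8-iodo-7-methyl-3-({[tri(propan-2-yl)silyl]oxy}methyl)octa-2,6-dienoate
Conditions: PPh3, I2, imidazole, CH2Cl2, 0 °C; used at once
Reagents that add atoms: iodine, II
Why: Appel-type iodination of the primary allylic alcohol under neutral conditions (SN2 at C9, no allylic transposition).

Step 5
Reactants: 9 ethyl hydroxyacetate
Product: 10 ethyl (oxan-2-yloxy)acetate
Conditions: 3,4-dihydro-2H-pyran, PPTS (cat.), CH2Cl2, rt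
Reagents that add atoms: 3,4-dihydro-2H-pyran, C1=COCCC1
Why: Acid-catalysed acetalisation to the THP ether, a protecting group that is inert to organolithium reagents, has no benzylic or allylic C–H, and is removed later by mild acetal exchange.

Step 6
Reactants: 10 ethyl (oxan-2-yloxy)acetate
Product: 11 lithium (oxan-2-yloxy)acetate
Conditions: LiOH·H2O, THF/H2O, rt; evaporate and dry
Reagents that add atoms: lithium hydroxide, [Li+].[OH-]
Why: Saponification; the lithium salt is isolated so that the acetal never meets acid.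

Step 7
Reactants: 11 lithium (oxan-2-yloxy)acetate; 12 (4S)-4-benzyl-1,3-oxazolidin-2-one
Product: 14 (4S)-4-benzyl-3-[(oxan-2-yloxy)acetyl]-1,3-oxazolidin-2-one, via mixed pivalic anhydride 13 (not isolated)
Conditions: t-BuCOCl, THF, −20 °C; 12, LiCl, Et3N, rt
Reagents that add atoms: none
Why: N-acylation of the oxazolidinone by a mixed anhydride under LiCl/Et3N activation; the only defined stereocentre comes from the commercial auxiliary.

Step 8
Reactants: 14 (4S)-4-benzyl-3-[(oxan-2-yloxy)acetyl]-1,3-oxazolidin-2-one; 8 ethyl (2Z,6E)-8-iodo-7-methyl-3-({[tri(propan-2-yl)silyl]oxy}methyl)octa-2,6-dienoate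
Product: 16 ethyl (2Z,6E,9R)-10-[(4S)-4-benzyl-2-oxo-1,3-oxazolidin-3-yl]-7-methyl-9-(oxan-2-yloxy)-10-oxo-3-({[tri(propan-2-yl)silyl]oxy}methyl)deca-2,6-dienoate, via sodium enolate 15 (not isolated)
Conditions: 14 (2 equiv), NaN(SiMe3)2, THF, −78 °C; 8, −78 → −45 °C
Reagents that add atoms: none
Why: Auxiliary-controlled alkylation of a chelated sodium Z-glycolate enolate with an allylic iodide; the benzyl group shields one enolate face, so the C8–C9 bond forms on the other and C8 is set R (C9 of the chain), while the hindered β,β-disubstituted enoate does not compete at −45 °C.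

Step 9
Reactants: 16 ethyl (2Z,6E,9R)-10-[(4S)-4-benzyl-2-oxo-1,3-oxazolidin-3-yl]-7-methyl-9-(oxan-2-yloxy)-10-oxo-3-({[tri(propan-2-yl)silyl]oxy}methyl)deca-2,6-dienoate
Product: 17 ethyl (2Z,6E,9R)-10-hydroxy-7-methyl-9-(oxan-2-yloxy)-3-({[tri(propan-2-yl)silyl]oxy}methyl)deca-2,6-dienoate
Conditions: NaBH4, THF/H2O (4:1), 0 °C → rt
Reagents that add atoms: none
Why: Reductive cleavage of the activated N-acyl oxazolidinone by borohydride; the conjugated ethyl ester is not reduced under these conditions and the auxiliary is recovered.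

Step 10
Reactants: 17 ethyl (2Z,6E,9R)-10-hydroxy-7-methyl-9-(oxan-2-yloxy)-3-({[tri(propan-2-yl)silyl]oxy}methyl)deca-2,6-dienoate
Product: 18 ethyl (2Z,6E,9R)-7-methyl-9-(oxan-2-yloxy)-10-oxo-3-({[tri(propan-2-yl)silyl]oxy}methyl)deca-2,6-dienoate
Conditions: Dess–Martin periodinane, NaHCO3, CH2Cl2, 0 °C → rt
Reagents that add atoms: none
Why: Dess–Martin oxidation under buffered conditions gives the α-alkoxy aldehyde without epimerising C8 and without touching the acetal or the silyl ether.

Step 11
Reactants: 18 ethyl (2Z,6E,9R)-7-methyl-9-(oxan-2-yloxy)-10-oxo-3-({[tri(propan-2-yl)silyl]oxy}methyl)deca-2,6-dienoate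
Product: 19 diethyl (2Z,6E,9R,10Z)-7,11-dimethyl-9-(oxan-2-yloxy)-3-({[tri(propan-2-yl)silyl]oxy}methyl)dodeca-2,6,10-trienedioate
Conditions: ethyl 2-[bis(2,2,2-trifluoroethoxy)phosphoryl]propanoate, KN(SiMe3)2, 18-crown-6, THF, −78 °C
Reagents that add atoms: ethyl 2-[bis(2,2,2-trifluoroethoxy)phosphoryl]propanoate, CCOC(=O)C(C)P(=O)(OCC(F)(F)F)OCC(F)(F)F
Why: Still–Gennari olefination: the electron-poor phosphonate with a crown-separated potassium ion eliminates from the kinetic adduct and gives the Z enoate, so C12 is cis to C8 across C7=C11, the geometry the ring contraction needs.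

Step 12
Reactants: 19 diethyl (2Z,6E,9R,10Z)-7,11-dimethyl-9-(oxan-2-yloxy)-3-({[tri(propan-2-yl)silyl]oxy}methyl)dodeca-2,6,10-trienedioate
Product: 20 (2Z,6E,9R,10Z)-7,11-dimethyl-9-(oxan-2-yloxy)-3-({[tri(propan-2-yl)silyl]oxy}methyl)dodeca-2,6,10-triene-1,12-diol
Conditions: i-Bu2AlH (5 equiv), CH2Cl2, −78 → −20 °C; aq. potassium sodium tartrate
Reagents that add atoms: none
Why: 1,2-Reduction of both conjugated esters to the two primary allylic alcohols (C6–OH and C12–OH) in one operation; olefin geometries are untouched.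

Step 13
Reactants: 20 (2Z,6E,9R,10Z)-7,11-dimethyl-9-(oxan-2-yloxy)-3-({[tri(propan-2-yl)silyl]oxy}methyl)dodeca-2,6,10-triene-1,12-diol
Product: 22 [(3Z,5R,7E,11Z)-3,7-dimethyl-5-(oxan-2-yloxy)-1-oxacyclotrideca-3,7,11-trien-11-yl]methanol, via silyl-protected macrocyclic ether 21 (not isolated)
Conditions: NaH (4 equiv), THF (2 mM), 1-(p-tolylsulfonyl)imidazole (1.05 equiv, slow addition), 0 → 40 °C; then MeOH, Bu4NF, rt
Reagents that add atoms: none
Why: Intramolecular Williamson etherification at high dilution: the dialkoxide is monosulfonylated in the flask at either primary allylic oxygen and the other alkoxide displaces it, both modes giving the same thirteen-membered ether; the bulky triisopropylsilyl group resists base-induced migration to O6, and fluoride then frees C15–OH for the key step.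

Step 14
Reactants: 22 [(3Z,5R,7E,11Z)-3,7-dimethyl-5-(oxan-2-yloxy)-1-oxacyclotrideca-3,7,11-trien-11-yl]methanol
Product: 24 (1R,2Z,6E,9R,10R)-3-({[tert-butyl(diphenyl)silyl]oxy}methyl)-7-methyl-9-(oxan-2-yloxy)-10-(prop-1-en-2-yl)cyclodeca-2,6-dien-1-ol, via dilithium dialkoxide 23 (not isolated)
Conditions: s-BuLi (2.3 equiv), THF, −78 → −40 °C; then t-BuPh2SiCl (1.2 equiv), −78 → 0 °C; NH4Cl (aq)
Reagents that add atoms: tert-butyl(chloro)diphenylsilane, CC(C)(C)[Si](Cl)(c1ccccc1)c1ccccc1
Why: The first equivalent of base makes the C15 lithium alkoxide, which sits cis to C6 on C4=C5 and holds the second equivalent next to C6–H, so the allylic α-oxy carbanion forms at C6 rather than at C12 (shielded by the C13 methyl on C11) or at the C8 methine. The carbanion attacks C7 through the five-membered envelope C6–O6–C12–C11=C7 while O6–C12 breaks ([2,3]-Wittig rearrangement); the closest known reaction type is the [2,3]-Wittig ring contraction of thirteen-membered cyclic diallyl ethers to ten-membered carbocyclic homoallylic alcohols. The ten-membered ring A is thus closed by transannular C6–C7 bond formation (ring contraction from 13 to 10 through a five-membered sigmatropic transition state), and C12 becomes the terminal methylene of the isopropenyl group on C7. The C6/C7 relationship is controlled by the Z geometry of C7=C11: C12, and with it O6, lies on the C8 side of C11, which puts O6 pseudo-axial on the chair-like bridge C5–C6–C7–C8–C9–C10 while the C11 unit is pseudo-equatorial, so H6 and H7 come out cis. The absolute sense is controlled by C8 (R): its acetal oxygen is pseudo-equatorial and anti to the forming bond, and H8 eclipses C7=C11 to avoid 1,3-allylic strain with C12H2, so C6 adds to the C7 face that places the C11 unit trans to O8, giving the 6R,7R,8R product (C7 has the geometry of the target; its label changes to S once O6 is acylated). The step needs regioselective lithiation and no 1,4-elimination from the C6 allyl anion; the alkoxide at C15 secures both, because an oxide cannot leave, which is why the silyl ether was removed in step 13. The primary alkoxide is then silylated in the flask in preference to the hindered secondary C6 alkoxide. The C8 configuration obtained is the opposite of the target and is corrected in step 21.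

Step 15
Reactants: 24 (1R,2Z,6E,9R,10R)-3-({[tert-butyl(diphenyl)silyl]oxy}methyl)-7-methyl-9-(oxan-2-yloxy)-10-(prop-1-en-2-yl)cyclodeca-2,6-dien-1-ol
Product: 26 (1R,2Z,6E,9R,10R)-3-({[tert-butyl(diphenyl)silyl]oxy}methyl)-10-(1-hydroxypropan-2-yl)-7-methyl-9-(oxan-2-yloxy)cyclodeca-2,6-dien-1-ol (both C11 epimers), via bis(9-BBN) adduct 25 (not isolated)
Conditions: 9-BBN (3 equiv), THF, 0 °C → rt; NaOH (aq), H2O2, 0 °C
Reagents that add atoms: hydrogen peroxide, OO
Why: Anti-Markovnikov hydroboration–oxidation with 9-BBN, which reacts with the 1,1-disubstituted isopropenyl group and leaves the two trisubstituted ring olefins alone; C11 is not controlled here.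

Step 16
Reactants: 26 (1R,2Z,6E,9R,10R)-3-({[tert-butyl(diphenyl)silyl]oxy}methyl)-10-(1-hydroxypropan-2-yl)-7-methyl-9-(oxan-2-yloxy)cyclodeca-2,6-dien-1-ol (both C11 epimers)
Product: 27 (3aS,4R,6E,10Z,11aR)-10-({[tert-butyl(diphenyl)silyl]oxy}methyl)-3,6-dimethyl-4-(oxan-2-yloxy)-3a,4,5,8,9,11a-hexahydrocyclodeca[b]furan-2(3H)-one (both C3 epimers)
Conditions: TEMPO (0.2 equiv), PhI(OAc)2 (2.5 equiv), CH2Cl2, rt
Reagents that add atoms: none
Why: Oxoammonium oxidation of the primary alcohol to the aldehyde, lactol formation with the C6 hydroxyl and further oxidation to the cis-fused γ-lactone (oxidative lactonisation of a 1,4-diol); the hindered secondary allylic alcohol is oxidised more slowly than the primary one.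

Step 17
Reactants: 27 (3aS,4R,6E,10Z,11aR)-10-({[tert-butyl(diphenyl)silyl]oxy}methyl)-3,6-dimethyl-4-(oxan-2-yloxy)-3a,4,5,8,9,11a-hexahydrocyclodeca[b]furan-2(3H)-one (both C3 epimers)
Product: 28 (3R,3aS,4R,6E,10Z,11aR)-10-({[tert-butyl(diphenyl)silyl]oxy}methyl)-3,6-dimethyl-4-(oxan-2-yloxy)-3a,4,5,8,9,11a-hexahydrocyclodeca[b]furan-2(3H)-one
Conditions: t-BuOK (0.3 equiv), t-BuOH/THF, 0 °C → rt
Reagents that add atoms: none
Why: Enolate-mediated epimerisation under thermodynamic control: the C13 methyl settles on the convex face of the cis-fused lactone, trans to C8 and cis to H7 (11R); C7 carries no leaving group, so the enolate cannot eliminate.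

Step 18
Reactants: 28 (3R,3aS,4R,6E,10Z,11aR)-10-({[tert-butyl(diphenyl)silyl]oxy}methyl)-3,6-dimethyl-4-(oxan-2-yloxy)-3a,4,5,8,9,11a-hexahydrocyclodeca[b]furan-2(3H)-one
Product: 29 (3R,3aS,4R,6E,10Z,11aR)-10-({[tert-butyl(diphenyl)silyl]oxy}methyl)-4-hydroxy-3,6-dimethyl-3a,4,5,8,9,11a-hexahydrocyclodeca[b]furan-2(3H)-one
Conditions: PPTS (0.2 equiv), MeOH, 40 °C
Reagents that add atoms: none
Why: Acetal exchange with methanol under weak acid removes the THP group; the tert-butyldiphenylsilyl ether survives and the acid is too weak to trigger transannular cyclisation of the diene.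

Step 19
Reactants: 30 ethyl 2-(hydroxymethyl)prop-2-enoate
Product: 31 ethyl 2-({[tert-butyl(dimethyl)silyl]oxy}methyl)prop-2-enoate
Conditions: t-BuMe2SiCl, imidazole, CH2Cl2, 0 °C → rt
Reagents that add atoms: tert-butyl(chloro)dimethylsilane, CC(C)(C)[Si](C)(C)Cl
Why: Standard silylation of the primary allylic alcohol, so that the acid can later be used as a Mitsunobu nucleophile without self-condensation.

Step 20
Reactants: 31 ethyl 2-({[tert-butyl(dimethyl)silyl]oxy}methyl)prop-2-enoate
Product: 32 2-({[tert-butyl(dimethyl)silyl]oxy}methyl)prop-2-enoic acid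
Conditions: LiOH, THF/H2O, 0 °C → rt; 1 M HCl to pH 4
Reagents that add atoms: lithium hydroxide, [Li+].[OH-]
Why: Saponification of the ethyl ester; the silyl ether survives brief, mild acidification.

Step 21
Reactants: 29 (3R,3aS,4R,6E,10Z,11aR)-10-({[tert-butyl(diphenyl)silyl]oxy}methyl)-4-hydroxy-3,6-dimethyl-3a,4,5,8,9,11a-hexahydrocyclodeca[b]furan-2(3H)-one; 32 2-({[tert-butyl(dimethyl)silyl]oxy}methyl)prop-2-enoic acid
Product: 33 (3R,3aS,4S,6E,10Z,11aR)-10-({[tert-butyl(diphenyl)silyl]oxy}methyl)-3,6-dimethyl-2-oxo-2,3,3a,4,5,8,9,11a-octahydrocyclodeca[b]furan-4-yl 2-({[tert-butyl(dimethyl)silyl]oxy}methyl)prop-2-enoate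
Conditions: PPh3, diisopropyl azodicarboxylate, 32 (2.5 equiv), toluene/THF, 0 °C → rt
Reagents that add atoms: none
Why: Mitsunobu esterification: the carboxylate of 32 displaces the alkoxyphosphonium group at C8 by SN2, which installs the acrylate and inverts C8 from R to S in the same step; O15 is silylated and no base is present to move the lactone.

Step 22
Reactants: 33 (3R,3aS,4S,6E,10Z,11aR)-10-({[tert-butyl(diphenyl)silyl]oxy}methyl)-3,6-dimethyl-2-oxo-2,3,3a,4,5,8,9,11a-octahydrocyclodeca[b]furan-4-yl 2-({[tert-butyl(dimethyl)silyl]oxy}methyl)prop-2-enoate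
Product: 34 (3R,3aS,4S,6E,10Z,11aR)-10-(hydroxymethyl)-3,6-dimethyl-2-oxo-2,3,3a,4,5,8,9,11a-octahydrocyclodeca[b]furan-4-yl 2-(hydroxymethyl)prop-2-enoate (CNP0167163.2)
Conditions: HF·pyridine, pyridine, THF, 0 °C → rt
Reagents that add atoms: none
Why: Buffered fluoride cleaves both primary silyl ethers; the conditions are neither basic enough for acyl migration or conjugate addition nor acidic enough for transannular cyclisation.

No step after step 14 is run above 40 °C, to avoid Cope rearrangement of the 1,5-diene.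

## Compound list

1 | tri(propan-2-yl)(prop-2-yn-1-yloxy)silane | C#CCO[Si](C(C)C)(C(C)C)C(C)C | starting material
2 | {3-[tri(propan-2-yl)silyloxy]prop-1-yn-1-yl}lithium | [Li]C#CCO[Si](C(C)C)(C(C)C)C(C)C | intermediate
3 | ethyl 4-{[tri(propan-2-yl)silyl]oxy}but-2-ynoate | CCOC(=O)C#CCO[Si](C(C)C)(C(C)C)C(C)C | intermediate
4 | 5-bromo-2-methylpent-2-ene | CC(C)=CCCBr | starting material
5 | (4-methylpent-3-en-1-yl)magnesium bromide | CC(C)=CCC[Mg]Br | intermediate
6 | ethyl (2Z)-7-methyl-3-({[tri(propan-2-yl)silyl]oxy}methyl)octa-2,6-dienoate | CCOC(=O)/C=C(\CO[Si](C(C)C)(C(C)C)C(C)C)CCC=C(C)C | intermediate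
7 | ethyl (2Z,6E)-8-hydroxy-7-methyl-3-({[tri(propan-2-yl)silyl]oxy}methyl)octa-2,6-dienoate | CCOC(=O)/C=C(\CO[Si](C(C)C)(C(C)C)C(C)C)CC/C=C(\C)CO | intermediate
8 | ethyl (2Z,6E)-8-iodo-7-methyl-3-({[tri(propan-2-yl)silyl]oxy}methyl)octa-2,6-dienoate | CCOC(=O)/C=C(\CO[Si](C(C)C)(C(C)C)C(C)C)CC/C=C(\C)CI | intermediate
9 | ethyl hydroxyacetate | CCOC(=O)CO | starting material
10 | ethyl (oxan-2-yloxy)acetate (racemic acetal) | CCOC(=O)COC1CCCCO1 | intermediate
11 | lithium (oxan-2-yloxy)acetate | [Li+].[O-]C(=O)COC1CCCCO1 | intermediate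
12 | (4S)-4-benzyl-1,3-oxazolidin-2-one | O=C1N[C@@H](Cc2ccccc2)CO1 | starting material
13 | (oxan-2-yloxy)acetic pivalic anhydride | CC(C)(C)C(=O)OC(=O)COC1CCCCO1 | intermediate
14 | (4S)-4-benzyl-3-[(oxan-2-yloxy)acetyl]-1,3-oxazolidin-2-one | O=C(COC1CCCCO1)N1C(=O)OC[C@@H]1Cc1ccccc1 | intermediate
15 | sodium (Z)-enolate of 14 | [Na]O/C(=C\OC1CCCCO1)N1C(=O)OC[C@@H]1Cc1ccccc1 | intermediate
16 | ethyl (2Z,6E,9R)-10-[(4S)-4-benzyl-2-oxo-1,3-oxazolidin-3-yl]-7-methyl-9-(oxan-2-yloxy)-10-oxo-3-({[tri(propan-2-yl)silyl]oxy}methyl)deca-2,6-dienoate (8R in target numbering) | CCOC(=O)/C=C(\CO[Si](C(C)C)(C(C)C)C(C)C)CC/C=C(\C)C[C@@H](OC1CCCCO1)C(=O)N1C(=O)OC[C@@H]1Cc1ccccc1 | intermediate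
17 | ethyl (2Z,6E,9R)-10-hydroxy-7-methyl-9-(oxan-2-yloxy)-3-({[tri(propan-2-yl)silyl]oxy}methyl)deca-2,6-dienoate | CCOC(=O)/C=C(\CO[Si](C(C)C)(C(C)C)C(C)C)CC/C=C(\C)C[C@@H](OC1CCCCO1)CO | intermediate
18 | ethyl (2Z,6E,9R)-7-methyl-9-(oxan-2-yloxy)-10-oxo-3-({[tri(propan-2-yl)silyl]oxy}methyl)deca-2,6-dienoate | CCOC(=O)/C=C(\CO[Si](C(C)C)(C(C)C)C(C)C)CC/C=C(\C)C[C@@H](OC1CCCCO1)C=O | intermediate
19 | diethyl (2Z,6E,9R,10Z)-7,11-dimethyl-9-(oxan-2-yloxy)-3-({[tri(propan-2-yl)silyl]oxy}methyl)dodeca-2,6,10-trienedioate | CCOC(=O)/C=C(\CO[Si](C(C)C)(C(C)C)C(C)C)CC/C=C(\C)C[C@@H](OC1CCCCO1)/C=C(/C)C(=O)OCC | intermediate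
20 | (2Z,6E,9R,10Z)-7,11-dimethyl-9-(oxan-2-yloxy)-3-({[tri(propan-2-yl)silyl]oxy}methyl)dodeca-2,6,10-triene-1,12-diol | OC/C=C(\CO[Si](C(C)C)(C(C)C)C(C)C)CC/C=C(\C)C[C@@H](OC1CCCCO1)/C=C(/C)CO | intermediate
21 | (3Z,5R,7E,11Z)-3,7-dimethyl-5-(oxan-2-yloxy)-11-({[tri(propan-2-yl)silyl]oxy}methyl)-1-oxacyclotrideca-3,7,11-triene | O([C@@H]1C/C(C)=C/CC/C(CO[Si](C(C)C)(C(C)C)C(C)C)=C/COC/C(C)=C\1)C2CCCCO2 | intermediate
22 | [(3Z,5R,7E,11Z)-3,7-dimethyl-5-(oxan-2-yloxy)-1-oxacyclotrideca-3,7,11-trien-11-yl]methanol | O([C@@H]1C/C(C)=C/CC/C(CO)=C/COC/C(C)=C\1)C2CCCCO2 | intermediate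
23 | dilithium (1R,2Z,6E,9R,10R)-7-methyl-3-(oxidomethyl)-9-(oxan-2-yloxy)-10-(prop-1-en-2-yl)cyclodeca-2,6-dien-1-olate | O([C@@H]1C/C(C)=C/CC/C(CO[Li])=C/[C@@H](O[Li])[C@H]1C(C)=C)C2CCCCO2 | intermediate
24 | (1R,2Z,6E,9R,10R)-3-({[tert-butyl(diphenyl)silyl]oxy}methyl)-7-methyl-9-(oxan-2-yloxy)-10-(prop-1-en-2-yl)cyclodeca-2,6-dien-1-ol (6R,7R,8R in target numbering) | O([C@@H]1C/C(C)=C/CC/C(CO[Si](c3ccccc3)(c3ccccc3)C(C)(C)C)=C/[C@@H](O)[C@H]1C(C)=C)C2CCCCO2 | intermediate
25 | bis(9-BBN) adduct of 24 (O6-borinate and C12-alkylborane; both C11 epimers) | O([C@@H]1C/C(C)=C/CC/C(CO[Si](c3ccccc3)(c3ccccc3)C(C)(C)C)=C/[C@@H](OB3C4CCCC3CCC4)[C@H]1C(C)CB3C4CCCC3CCC4)C2CCCCO2 | intermediate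
26 | (1R,2Z,6E,9R,10R)-3-({[tert-butyl(diphenyl)silyl]oxy}methyl)-10-(1-hydroxypropan-2-yl)-7-methyl-9-(oxan-2-yloxy)cyclodeca-2,6-dien-1-ol (both C11 epimers) | O([C@@H]1C/C(C)=C/CC/C(CO[Si](c3ccccc3)(c3ccccc3)C(C)(C)C)=C/[C@@H](O)[C@H]1C(C)CO)C2CCCCO2 | intermediate
27 | (3aS,4R,6E,10Z,11aR)-10-({[tert-butyl(diphenyl)silyl]oxy}methyl)-3,6-dimethyl-4-(oxan-2-yloxy)-3a,4,5,8,9,11a-hexahydrocyclodeca[b]furan-2(3H)-one (both C3 epimers) | O([C@@H]1C/C(C)=C/CC/C(CO[Si](c3ccccc3)(c3ccccc3)C(C)(C)C)=C/[C@H]4OC(=O)C(C)[C@@H]14)C2CCCCO2 | intermediate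
28 | (3R,3aS,4R,6E,10Z,11aR)-10-({[tert-butyl(diphenyl)silyl]oxy}methyl)-3,6-dimethyl-4-(oxan-2-yloxy)-3a,4,5,8,9,11a-hexahydrocyclodeca[b]furan-2(3H)-one | O([C@@H]1C/C(C)=C/CC/C(CO[Si](c3ccccc3)(c3ccccc3)C(C)(C)C)=C/[C@H]4OC(=O)[C@H](C)[C@@H]14)C2CCCCO2 | intermediate
29 | (3R,3aS,4R,6E,10Z,11aR)-10-({[tert-butyl(diphenyl)silyl]oxy}methyl)-4-hydroxy-3,6-dimethyl-3a,4,5,8,9,11a-hexahydrocyclodeca[b]furan-2(3H)-one | O[C@@H]1C/C(C)=C/CC/C(CO[Si](c3ccccc3)(c3ccccc3)C(C)(C)C)=C/[C@H]2OC(=O)[C@H](C)[C@@H]12 | intermediate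
30 | ethyl 2-(hydroxymethyl)prop-2-enoate | C=C(CO)C(=O)OCC | starting material
31 | ethyl 2-({[tert-butyl(dimethyl)silyl]oxy}methyl)prop-2-enoate | C=C(CO[Si](C)(C)C(C)(C)C)C(=O)OCC | intermediate
32 | 2-({[tert-butyl(dimethyl)silyl]oxy}methyl)prop-2-enoic acid | C=C(CO[Si](C)(C)C(C)(C)C)C(=O)O | intermediate
33 | (3R,3aS,4S,6E,10Z,11aR)-10-({[tert-butyl(diphenyl)silyl]oxy}methyl)-3,6-dimethyl-2-oxo-2,3,3a,4,5,8,9,11a-octahydrocyclodeca[b]furan-4-yl 2-({[tert-butyl(dimethyl)silyl]oxy}methyl)prop-2-enoate | C=C(CO[Si](C)(C)C(C)(C)C)C(=O)O[C@H]1C/C(C)=C/CC/C(CO[Si](c3ccccc3)(c3ccccc3)C(C)(C)C)=C/[C@H]2OC(=O)[C@H](C)[C@@H]12 | intermediate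
34 | (3R,3aS,4S,6E,10Z,11aR)-10-(hydroxymethyl)-3,6-dimethyl-2-oxo-2,3,3a,4,5,8,9,11a-octahydrocyclodeca[b]furan-4-yl 2-(hydroxymethyl)prop-2-enoate | C=C(CO)C(=O)O[C@H]1C/C(C)=C/CC/C(CO)=C/[C@H]2OC(=O)[C@H](C)[C@@H]12 | target

## Step count and least certain steps

Total: 22 steps. Longest linear sequence: 17 steps (steps 1–4, 8–18, 21, 22). Steps 5–7 (imide 14) and 19–20 (acid 32) are side branches.

**Step 14 (key step).**
- What may go wrong: lithiation at C12 or at the C8 methine instead of C6, followed by ring contraction onto C4 or 1,4-elimination of the C8 oxygen; a competing [1,2]-shift if the temperature rises; weak transmission of the C8 configuration to the C7 face, because the forming ring can also pass through a twist conformation; over-silylation at O6 in the trapping.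

**Step 21 (esterification with inversion at C8).**
- What may go wrong: slow SN2 at a secondary carbinol flanked by the C7 branch, leading to elimination towards C9 or C7; participation of the lactone carbonyl with net retention or translactonisation; the acid is only moderately acidic.
- Fallback: set out from 29. Dess–Martin oxidation should give the C8 ketone F1. LiBH(s-Bu)3 at −78 °C should attack anti to the C7 branch and give the 8S alcohol F2. Yamaguchi esterification (2,4,6-trichlorobenzoyl chloride, Et3N, DMAP) with 32, now with retention, returns to the route at 33. F1 is a β-acyloxy ketone and must be reduced at once.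

**Step 13 (thirteen-membered ether).**
- What may go wrong: double sulfonylation or oligomerisation instead of ring closure; SN2′ closure; slow silyl migration from O15 to the neighbouring O6 alkoxide.
- Fallback: set out from 20. MsCl, LiCl and 2,4,6-collidine in DMF should give the bis(allylic chloride) F3. Under phase-transfer hydroxide (50% NaOH, Bu4NHSO4, toluene, high dilution) one chloride is hydrolysed and the resulting alkoxide closes the ring on the other, which returns to the route at 21 and, after Bu4NF, at 22. Here both carbons are electrophiles and the oxygen comes from hydroxide.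

**Step 17 (C11 equilibration).**
- What may go wrong: an equilibrium position that leaves too much of the 11-epimer; slow enolisation of a hindered lactone.
- Fallback: set out from 24 and set C11 kinetically instead. Thexylborane binds first to the C6 oxygen and then hydroborates the isopropenyl group intramolecularly through a six-membered chair with the C13 methyl and C8 equatorial. After oxidation this should give the 11R component of 26 only, which step 16 converts directly into 28. No new compound is needed.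

## Further compounds

F1 | step 21 | (3R,3aR,6E,10Z,11aR)-10-({[tert-butyl(diphenyl)silyl]oxy}methyl)-3,6-dimethyl-3a,5,8,9-tetrahydrocyclodeca[b]furan-2,4(3H,11aH)-dione | O=C1C/C(C)=C/CC/C(CO[Si](c3ccccc3)(c3ccccc3)C(C)(C)C)=C/[C@H]2OC(=O)[C@H](C)[C@@H]12
F2 | step 21 | (3R,3aS,4S,6E,10Z,11aR)-10-({[tert-butyl(diphenyl)silyl]oxy}methyl)-4-hydroxy-3,6-dimethyl-3a,4,5,8,9,11a-hexahydrocyclodeca[b]furan-2(3H)-one | O[C@H]1C/C(C)=C/CC/C(CO[Si](c3ccccc3)(c3ccccc3)C(C)(C)C)=C/[C@H]2OC(=O)[C@H](C)[C@@H]12
F3 | step 13 | (2Z,6E,9R,10Z)-1,12-dichloro-7,11-dimethyl-9-(oxan-2-yloxy)-3-({[tri(propan-2-yl)silyl]oxy}methyl)dodeca-2,6,10-triene | ClC/C=C(\CO[Si](C(C)C)(C(C)C)C(C)C)CC/C=C(\C)C[C@@H](OC1CCCCO1)/C=C(/C)CCl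
F0 | step 17 | none | none
A1 | alternative 1 | methyl (2Z,4R,7E,11Z)-2-(bromomethyl)-11-({[tert-butyl(diphenyl)silyl]oxy}methyl)-7-methyl-13-oxo-4-[(triethylsilyl)oxy]trideca-2,7,11-trienoate | O=C/C=C(\CO[Si](c1ccccc1)(c1ccccc1)C(C)(C)C)CC/C=C(\C)C[C@@H](O[Si](CC)(CC)CC)/C=C(\CBr)C(=O)OC
A2 | alternative 1 | (3aR,4R,6E,10Z,11aR)-10-({[tert-butyl(diphenyl)silyl]oxy}methyl)-6-methyl-3-methylidene-4-[(triethylsilyl)oxy]-3a,4,5,8,9,11a-hexahydrocyclodeca[b]furan-2(3H)-one | CC[Si](CC)(CC)O[C@@H]1C/C(C)=C/CC/C(CO[Si](c3ccccc3)(c3ccccc3)C(C)(C)C)=C/[C@H]2OC(=O)C(=C)[C@@H]12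
A3 | alternative 2 | 3-({[tert-butyl(diphenyl)silyl]oxy}methyl)-1-[(1E)-1-(methoxymethoxy)-3-methylbuta-1,3-dien-2-yl]-6-(prop-1-en-2-yl)cyclohex-2-en-1-ol | C=C(C)[C@H]1CCC(CO[Si](c2ccccc2)(c2ccccc2)C(C)(C)C)=C[C@@]1(O)/C(=C/OCOC)C(C)=C
A4 | alternative 2 | (2E,6E)-3-({[tert-butyl(diphenyl)silyl]oxy}methyl)-9-(methoxymethoxy)-7-methyl-10-(prop-1-en-2-yl)cyclodeca-2,6-dien-1-one | O=C1/C=C(CO[Si](c2ccccc2)(c2ccccc2)C(C)(C)C)\CC/C=C(\C)C[C@@H](OCOC)[C@H]1C(C)=C
A5 | alternative 3 | eudesm-4-en-6,12-olide precursor: 15-[tert-butyl(diphenyl)silyl]oxy-1-(methanesulfonyloxy)-8-(oxan-2-yloxy)-11,13-dihydroeudesm-4-en-6,12-olide | CS(=O)(=O)O[C@H]1CCC(CO[Si](c2ccccc2)(c2ccccc2)C(C)(C)C)=C2[C@H]3OC(=O)[C@H](C)[C@@H]3[C@@H](OC4CCCCO4)C[C@]12C
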